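Rings are lettered along the chain A–O–B–O–C–O–D–O–E–O–F–O–G, with A the 2,4,6-trihydroxyphenyl end and G the 3,4,5-trihydroxyphenyl end. The plan rests on ring F: its ether oxygens sit para to each other on F C1 (to E C2) and F C4 (to G C1), hydroxyls occupy F C3 and F C5, and the F C4–O bond is therefore hemmed in on both sides.
Ring F is built, not coupled. F C1–C2 come from the ethynyl ether of the ring E phenol. F C3–C6 come from a 4-aryloxy-3-ethoxycyclobutenone that already carries G–O on the future F C4. The benzannulation makes F C2–C3 and F C1–C6.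
Rings D and B have the same 1,4-dioxy-3,5-dihydroxy pattern and come from one linchpin, 5-bromo-2-fluoro-3-methoxybenzaldehyde. SNAr at C–F makes the crowded D C4–O–E C1 (B C4–O–C C1) bond, Baeyer–Villiger oxidation turns CHO into the second flanking oxygen, and C–Br takes the hindered phenol of ring C (ring A) by Ullmann coupling.
Order: E and G enter as bought arenes, F is the only ring formed (step 9), then D, C, B and A are attached in that order, and BBr3 frees all seventeen hydroxyls at the end.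

Key step: step 9

Remark: the target has no stereocentre and its diaryl ether axes are taken as freely rotating, so no configuration has to be set. Cyclobutenone 18 is used as the racemate.
Locants:
- In B, D and F, C1 bears the oxygen towards ring A and C4 the oxygen towards ring G.
- In E, C1–O goes to D and C2–O to F (oxygens also on C3 and C5).
- In C, C1–O goes to B and C6–O to D (oxygens also on C3, C4 and C5).

Step 1
Reactants: 1 2-hydroxy-4,6-dimethoxybenzaldehyde
Product: 2 2-(benzyloxy)-4,6-dimethoxybenzaldehyde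
Conditions: BnBr, K2CO3, DMF, 60 °C
Reagents that add atoms: benzyl bromide, BrCc1ccccc1
Why: Williamson etherification: carbonate frees the chelated phenoxide, which displaces bromide by SN2 and marks E C1–O with the one group that hydrogenolysis can later remove.

Step 2
Reactants: 2 2-(benzyloxy)-4,6-dimethoxybenzaldehyde
Product: 4 2-(benzyloxy)-4,6-dimethoxyphenol, via aryl formate 3 (not isolated)
Conditions: mCPBA, CH2Cl2, 0 °C to rt; crude formate, K2CO3 (cat.), MeOH, rt
Reagents that add atoms: mCPBA, OOC(=O)c1cccc(Cl)c1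
Why: Baeyer–Villiger oxidation: with oxygen donors on both ortho positions and the para position the aryl group migrates in the Criegee adduct in preference to hydride, and formate 3 is cleaved by mild transesterification to the E C2 phenol.

Step 3
Reactants: 4 2-(benzyloxy)-4,6-dimethoxyphenol; 5 trichloroethylene
Product: 7 1-(benzyloxy)-2-{[(E)-1,2-dichloroethenyl]oxy}-3,5-dimethoxybenzene, via dichloroacetylene 6 (not isolated)
Conditions: K2CO3, DMF, 70 °C, Ar, closed vessel
Reagents that add atoms: none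
Why: Elimination–addition: carbonate strips HCl from trichloroethylene and the phenoxide adds anti across the small, linear dichloroacetylene 6, the known route from phenols to aryl (E)-1,2-dichlorovinyl ethers, which two ortho substituents hinder little.

Step 4
Reactants: 7 1-(benzyloxy)-2-{[(E)-1,2-dichloroethenyl]oxy}-3,5-dimethoxybenzene
Product: 10 1-(benzyloxy)-2-(ethynyloxy)-3,5-dimethoxybenzene, via chloroethynyl ether 8 (not isolated), via lithium acetylide 9 (not isolated)
Conditions: n-BuLi (2.2 equiv), THF, −78 to −40 °C; then H2O, −78 °C to rt; used at once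
Reagents that add atoms: none
Why: Known conversion of a dichlorovinyl ether into an ynol ether: the first n-BuLi removes the vinyl proton and LiCl is lost to give chloroalkyne 8, the second exchanges chlorine for lithium, and protonation of acetylide 9 gives the terminal aryl ethynyl ether, the low temperature keeping the benzyl ether and the ring C–H bonds out of play.

Step 5
Reactants: 11 3,4,5-trimethoxyphenol; 12 methyl bromoacetate
Product: 13 methyl (3,4,5-trimethoxyphenoxy)acetate
Conditions: K2CO3, acetone, reflux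
Reagents that add atoms: none
Why: Williamson etherification of an unhindered phenoxide with an activated primary bromide (SN2); the two carbons brought in become F C4 and F C3.

Step 6
Reactants: 13 methyl (3,4,5-trimethoxyphenoxy)acetate
Product: 14 (3,4,5-trimethoxyphenoxy)acetic acid
Conditions: LiOH, THF/H2O, rt; then 1 M HCl
Reagents that add atoms: lithium hydroxide, [Li+].[OH-]
Why: Saponification (acyl substitution by hydroxide) of an unhindered methyl ester, to which the aryl ethers are inert.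

Step 7
Reactants: 14 (3,4,5-trimethoxyphenoxy)acetic acid
Product: 15 (3,4,5-trimethoxyphenoxy)acetyl chloride
Conditions: (COCl)2, DMF (cat.), CH2Cl2, 0 °C to rt; evaporation
Reagents that add atoms: oxalyl chloride, ClC(=O)C(Cl)=O
Why: Acid chloride formation under DMF catalysis runs cold and without strong acid, so the electron-rich ring is left alone.

Step 8
Reactants: 15 (3,4,5-trimethoxyphenoxy)acetyl chloride; 16 ethoxyacetylene
Product: 18 rac-3-ethoxy-4-(3,4,5-trimethoxyphenoxy)cyclobut-2-en-1-one, via aryloxyketene 17 (not isolated)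
Conditions: 16 (3 equiv), Et3N, Et2O/hexanes, 0 °C to rt, slow addition of 15
Reagents that add atoms: none
Why: Dehydrochlorination gives aryloxyketene 17, which ethoxyacetylene captures in the known ketene–ynol ether [2+2] cycloaddition; the alkyne CH terminus bonds to the ketene carbonyl carbon, so OEt ends on C3 and the aryloxy group on C4, whose new stereocentre forms racemic and is erased in step 9.

Step 9
Reactants: 10 1-(benzyloxy)-2-(ethynyloxy)-3,5-dimethoxybenzene; 18 rac-3-ethoxy-4-(3,4,5-trimethoxyphenoxy)cyclobut-2-en-1-one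
Product: 23 5-[2-(benzyloxy)-4,6-dimethoxyphenoxy]-3-ethoxy-2-(3,4,5-trimethoxyphenoxy)phenol, via vinylketene 19 (not isolated), via vinylcyclobutenone 20 (not isolated), via dienylketene 21 (not isolated), via cyclohexadienone 22 (not isolated)
Conditions: 18 (1.3 equiv), PhMe, 80 °C then 110 °C, sealed tube, Ar
Reagents that add atoms: none
Why: Conrotatory 4π opening of 18 breaks its C1–C4 bond, the aryloxy donor turning outward and easing the opening, and gives vinylketene 19. The ketene C=C of 19 adds [2+2] to alkyne 10, joining the alkyne CH to the ketene carbonyl carbon (F C2–C3) and the oxygen-bearing alkyne carbon to the ketene alpha carbon (F C1–C6), to give 20. A second 4π opening of 20 gives dienylketene 21, ring F closes by a disrotatory 6π electrocyclisation between the ketene carbon (F C3) and the aryloxy-bearing terminus (F C4), and dienone 22 tautomerises to phenol 23. The closest known reaction type is the Danheiser benzannulation of cyclobutenones with alkoxy- and silyloxyalkynes; an aryl ethynyl ether is polarised in the same sense, is less nucleophilic, but cannot fragment by retro-ene loss of an alkene on heating as alkyl ynol ethers do. The step needs regioselectivity in the ketene–alkyne addition, and the alkyne oxygen secures it by making the CH terminus the nucleophile, which places E–O on F C1, meta to the new hydroxyl and para to G–O. No stereocentre survives, since the sp3 carbons of 18, 20 and 22 all become aromatic.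

Step 10
Reactants: 23 5-[2-(benzyloxy)-4,6-dimethoxyphenoxy]-3-ethoxy-2-(3,4,5-trimethoxyphenoxy)phenol
Product: 24 5-[2-(benzyloxy)-4,6-dimethoxyphenoxy]-1-ethoxy-3-methoxy-2-(3,4,5-trimethoxyphenoxy)benzene
Conditions: MeI, K2CO3, DMF, rt
Reagents that add atoms: iodomethane, CI
Why: Williamson methylation of the only free hydroxyl (F C3–OH), so that the phenol freed in step 11 is the sole nucleophile in step 13.

Step 11
Reactants: 24 5-[2-(benzyloxy)-4,6-dimethoxyphenoxy]-1-ethoxy-3-methoxy-2-(3,4,5-trimethoxyphenoxy)benzene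
Product: 25 2-[3-ethoxy-5-methoxy-4-(3,4,5-trimethoxyphenoxy)phenoxy]-3,5-dimethoxyphenol (trimer E–F–G with free E C1–OH)
Conditions: H2 (1 atm), 10% Pd/C, EtOAc/MeOH, rt
Reagents that add atoms: none
Why: Catalytic hydrogenolysis cleaves only the benzylic C–O bond, while diaryl, methyl and ethyl ethers are inert.

Step 12
Reactants: 26 4-bromo-1-fluoro-2-methoxybenzene
Product: 29 5-bromo-2-fluoro-3-methoxybenzaldehyde, via aryllithium 27 (not isolated), via hemiaminal alkoxide 28 (not isolated)
Conditions: LiN(i-Pr)2 (1.05 equiv), THF, −78 °C; DMF, −78 to 0 °C; then H2O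
Reagents that add atoms: N,N-dimethylformamide, CN(C)C=O
Why: Directed ortho-metalation and formylation: fluorine acidifies its neighbouring C–H most strongly, the amide base deprotonates there without bromine–lithium exchange, aryllithium 27 holds its fluoride at −78 °C, and DMF traps it as alkoxide 28, which collapses to the aldehyde on aqueous work-up.

Step 13
Reactants: 25 trimer E–F–G phenol; 29 5-bromo-2-fluoro-3-methoxybenzaldehyde
Product: 30 5-bromo-2-{2-[3-ethoxy-5-methoxy-4-(3,4,5-trimethoxyphenoxy)phenoxy]-3,5-dimethoxyphenoxy}-3-methoxybenzaldehyde (tetramer D–E–F–G aldehyde)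
Conditions: K2CO3, DMF, 90 °C
Reagents that add atoms: none
Why: SNAr by addition–elimination: the ortho formyl group and the para bromine stabilise the Meisenheimer adduct, fluoride leaves, C–Br is untouched, and the D C4–O–E C1 bond is made without a metal at a carbon that will be flanked on both sides.

Step 14
Reactants: 30 tetramer D–E–F–G aldehyde
Product: 32 tetramer phenol (30 with OH in place of CHO on D C5), via tetramer formate 31 (not isolated)
Conditions: mCPBA, CH2Cl2, 0 °C to rt; crude formate, K2CO3 (cat.), MeOH, rt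
Reagents that add atoms: mCPBA, OOC(=O)c1cccc(Cl)c1
Why: Baeyer–Villiger oxidation: the ortho aryloxy donor favours aryl over hydride migration, as with 2-alkoxy-5-bromobenzaldehydes, and methanolysis of formate 31 uncovers D C5–OH.

Step 15
Reactants: 32 tetramer phenol
Product: 33 5-bromo-2-{2-[3-ethoxy-5-methoxy-4-(3,4,5-trimethoxyphenoxy)phenoxy]-3,5-dimethoxyphenoxy}-1,3-dimethoxybenzene (tetramer bromide)
Conditions: MeI, K2CO3, DMF, rt
Reagents that add atoms: iodomethane, CI
Why: Williamson methylation caps D C5–OH so that no phenol of the bromide itself competes in the copper coupling.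

Step 16
Reactants: 11 3,4,5-trimethoxyphenol
Product: 34 5-(benzyloxy)-1,2,3-trimethoxybenzene
Conditions: BnBr, K2CO3, DMF, rt
Reagents that add atoms: benzyl bromide, BrCc1ccccc1
Why: Williamson etherification (SN2) puts the removable group on the oxygen that becomes C C1–O.

Step 17
Reactants: 34 5-(benzyloxy)-1,2,3-trimethoxybenzene
Product: 36 2-(benzyloxy)-4,5,6-trimethoxybenzaldehyde, via iminium chloride 35 (not isolated)
Conditions: POCl3, DMF, 0 °C to rt; then H2O
Reagents that add atoms: N,N-dimethylformamide, CN(C)C=O; water, O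
Why: Vilsmeier–Haack formylation: the two free ring positions of 34 are equivalent and each is activated by ortho and para oxygen donors, so a single aldehyde results after hydrolysis of iminium salt 35.

Step 18
Reactants: 36 2-(benzyloxy)-4,5,6-trimethoxybenzaldehyde
Product: 38 2-(benzyloxy)-4,5,6-trimethoxyphenol, via aryl formate 37 (not isolated)
Conditions: mCPBA, CH2Cl2, 0 °C to rt; crude formate, K2CO3 (cat.), MeOH, rt, Ar
Reagents that add atoms: mCPBA, OOC(=O)c1cccc(Cl)c1
Why: Baeyer–Villiger oxidation as in step 2: the strongly donor-substituted aryl group migrates and methanolysis of formate 37 gives the C C6 phenol.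

Step 19
Reactants: 33 tetramer bromide; 38 2-(benzyloxy)-4,5,6-trimethoxyphenol
Product: 39 pentamer C–D–E–F–G benzyl ether (33 with the 2-(benzyloxy)-4,5,6-trimethoxyphenoxy group in place of Br on D C1)
Conditions: CuI (10 mol %), picolinic acid (20 mol %), K3PO4, DMSO, 100 °C, Ar
Reagents that add atoms: none
Why: Ligand-accelerated Ullmann diaryl ether coupling: all the crowding lies on the phenol, a case the CuI/picolinic acid system is known to handle, while D C1–Br has hydrogen on both neighbouring carbons.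

Step 20
Reactants: 39 pentamer benzyl ether
Product: 40 pentamer phenol (39 with free OH on C C1)
Conditions: H2 (1 atm), 10% Pd/C, EtOAc/MeOH, rt
Reagents that add atoms: none
Why: Catalytic hydrogenolysis of the single benzyl ether; no halogen or other reducible group is present at this stage.

Step 21
Reactants: 40 pentamer phenol; 29 5-bromo-2-fluoro-3-methoxybenzaldehyde
Product: 41 hexamer B–C–D–E–F–G aldehyde (40 arylated on C C1–O by the 4-bromo-2-formyl-6-methoxyphenyl group)
Conditions: K2CO3, DMF, 90 °C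
Reagents that add atoms: none
Why: SNAr as in step 13: activation by the ortho formyl group forms the B C4–O–C C1 bond and leaves B C1–Br in place.

Step 22
Reactants: 41 hexamer aldehyde
Product: 43 hexamer phenol (41 with OH in place of CHO on B C5), via hexamer formate 42 (not isolated)
Conditions: mCPBA, CH2Cl2, 0 °C to rt; crude formate, K2CO3 (cat.), MeOH, rt
Reagents that add atoms: mCPBA, OOC(=O)c1cccc(Cl)c1
Why: Baeyer–Villiger oxidation as in step 14: aryl migration is directed by the ortho aryloxy donor and is followed by methanolysis of formate 42.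

Step 23
Reactants: 43 hexamer phenol
Product: 44 hexamer bromide (43 with OMe on B C5)
Conditions: MeI, K2CO3, DMF, rt
Reagents that add atoms: iodomethane, CI
Why: Williamson methylation removes the only phenol of the bromide before the last copper coupling.

Step 24
Reactants: 44 hexamer bromide; 45 2,4,6-trimethoxyphenol
Product: 46 protected heptamer (44 with the 2,4,6-trimethoxyphenoxy group in place of Br on B C1; sixteen OMe groups plus OEt on F C5)
Conditions: CuI (10 mol %), picolinic acid (20 mol %), K3PO4, DMSO, 100 °C, Ar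
Reagents that add atoms: none
Why: Ullmann diaryl ether coupling as in step 19, pairing a 2,6-disubstituted phenol with a bromide carbon that has no ortho substituent.

Step 25
Reactants: 46 protected heptamer
Product: 47 CNP0351377.0
Conditions: BBr3 (about 2 equiv per ether), CH2Cl2, −78 °C to rt, Ar; then MeOH, 0 °C, repeated evaporation from MeOH
Reagents that add atoms: none
Why: Lewis acid ether cleavage: boron binds each alkyl aryl ether oxygen and bromide attacks the methyl or ethyl carbon by SN2, whereas the six diaryl ether links offer no sp3 carbon and stay intact.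

Compound list
1 | 2-hydroxy-4,6-dimethoxybenzaldehyde | COc1cc(O)c(C=O)c(OC)c1 | starting material
2 | 2-(benzyloxy)-4,6-dimethoxybenzaldehyde | COc1cc(OCc2ccccc2)c(C=O)c(OC)c1 | intermediate
3 | 2-(benzyloxy)-4,6-dimethoxyphenyl formate | COc1cc(OCc2ccccc2)c(OC=O)c(OC)c1 | intermediate
4 | 2-(benzyloxy)-4,6-dimethoxyphenol | COc1cc(OCc2ccccc2)c(O)c(OC)c1 | intermediate
5 | trichloroethylene | ClC=C(Cl)Cl | starting material
6 | dichloroacetylene | ClC#CCl | intermediate
7 | 1-(benzyloxy)-2-{[(E)-1,2-dichloroethenyl]oxy}-3,5-dimethoxybenzene | Cl/C=C(/Cl)Oc1c(OCc2ccccc2)cc(OC)cc1OC | intermediate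
8 | 1-(benzyloxy)-2-[(chloroethynyl)oxy]-3,5-dimethoxybenzene | ClC#COc1c(OCc2ccccc2)cc(OC)cc1OC | intermediate
9 | lithium [2-(benzyloxy)-4,6-dimethoxyphenoxy]acetylide | [Li]C#COc1c(OCc2ccccc2)cc(OC)cc1OC | intermediate
10 | 1-(benzyloxy)-2-(ethynyloxy)-3,5-dimethoxybenzene | C#COc1c(OCc2ccccc2)cc(OC)cc1OC | intermediate
11 | 3,4,5-trimethoxyphenol | COc1cc(O)cc(OC)c1OC | starting material
12 | methyl bromoacetate | COC(=O)CBr | starting material
13 | methyl (3,4,5-trimethoxyphenoxy)acetate | COC(=O)COc1cc(OC)c(OC)c(OC)c1 | intermediate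
14 | (3,4,5-trimethoxyphenoxy)acetic acid | OC(=O)COc1cc(OC)c(OC)c(OC)c1 | intermediate
15 | (3,4,5-trimethoxyphenoxy)acetyl chloride | ClC(=O)COc1cc(OC)c(OC)c(OC)c1 | intermediate
16 | ethoxyacetylene | CCOC#C | starting material
17 | (3,4,5-trimethoxyphenoxy)ketene | O=C=COc1cc(OC)c(OC)c(OC)c1 | intermediate
18 | rac-3-ethoxy-4-(3,4,5-trimethoxyphenoxy)cyclobut-2-en-1-one | CCOC1=CC(=O)C1Oc1cc(OC)c(OC)c(OC)c1 | intermediate
19 | (3Z)-3-ethoxy-4-(3,4,5-trimethoxyphenoxy)buta-1,3-dien-1-one | O=C=C/C(OCC)=C/Oc1cc(OC)c(OC)c(OC)c1 | intermediate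
20 | rac-3-[2-(benzyloxy)-4,6-dimethoxyphenoxy]-4-[(Z)-1-ethoxy-2-(3,4,5-trimethoxyphenoxy)ethenyl]cyclobut-2-en-1-one | O=C1C=C(Oc2c(OCc3ccccc3)cc(OC)cc2OC)C1/C(OCC)=C/Oc1cc(OC)c(OC)c(OC)c1 | intermediate
21 | (3E,5Z)-3-[2-(benzyloxy)-4,6-dimethoxyphenoxy]-5-ethoxy-6-(3,4,5-trimethoxyphenoxy)hexa-1,3,5-trien-1-one | O=C=C/C(Oc1c(OCc2ccccc2)cc(OC)cc1OC)=C\C(OCC)=C\Oc1cc(OC)c(OC)c(OC)c1 | intermediate
22 | rac-3-[2-(benzyloxy)-4,6-dimethoxyphenoxy]-5-ethoxy-6-(3,4,5-trimethoxyphenoxy)cyclohexa-2,4-dien-1-one | O=C1C=C(Oc2c(OCc3ccccc3)cc(OC)cc2OC)C=C(OCC)C1Oc1cc(OC)c(OC)c(OC)c1 | intermediate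
23 | 5-[2-(benzyloxy)-4,6-dimethoxyphenoxy]-3-ethoxy-2-(3,4,5-trimethoxyphenoxy)phenol | Oc1cc(Oc2c(OCc3ccccc3)cc(OC)cc2OC)cc(OCC)c1Oc1cc(OC)c(OC)c(OC)c1 | intermediate
24 | 5-[2-(benzyloxy)-4,6-dimethoxyphenoxy]-1-ethoxy-3-methoxy-2-(3,4,5-trimethoxyphenoxy)benzene | COc1cc(Oc2c(OCc3ccccc3)cc(OC)cc2OC)cc(OCC)c1Oc1cc(OC)c(OC)c(OC)c1 | intermediate
25 | 2-[3-ethoxy-5-methoxy-4-(3,4,5-trimethoxyphenoxy)phenoxy]-3,5-dimethoxyphenol (trimer E–F–G phenol) | Oc1cc(OC)cc(OC)c1Oc2cc(OC)c(Oc3cc(OC)c(OC)c(OC)c3)c(OCC)c2 | intermediate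
26 | 4-bromo-1-fluoro-2-methoxybenzene | COc1cc(Br)ccc1F | starting material
27 | (5-bromo-2-fluoro-3-methoxyphenyl)lithium | COc1cc(Br)cc([Li])c1F | intermediate
28 | lithium (5-bromo-2-fluoro-3-methoxyphenyl)(dimethylamino)methanolate | COc1cc(Br)cc(C([O-])N(C)C)c1F.[Li+] | intermediate
29 | 5-bromo-2-fluoro-3-methoxybenzaldehyde | COc1cc(Br)cc(C=O)c1F | intermediate
30 | tetramer D–E–F–G aldehyde (Br on D C1, OMe on D C3, CHO on D C5) | O=Cc1cc(Br)cc(OC)c1Oc2cc(OC)cc(OC)c2Oc3cc(OC)c(Oc4cc(OC)c(OC)c(OC)c4)c(OCC)c3 | intermediate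
31 | tetramer formate (OCHO on D C5) | O=COc1cc(Br)cc(OC)c1Oc2cc(OC)cc(OC)c2Oc3cc(OC)c(Oc4cc(OC)c(OC)c(OC)c4)c(OCC)c3 | intermediate
32 | tetramer phenol (OH on D C5) | Oc1cc(Br)cc(OC)c1Oc2cc(OC)cc(OC)c2Oc3cc(OC)c(Oc4cc(OC)c(OC)c(OC)c4)c(OCC)c3 | intermediate
33 | tetramer bromide (OMe on D C3 and D C5, Br on D C1) | COc1cc(Br)cc(OC)c1Oc2cc(OC)cc(OC)c2Oc3cc(OC)c(Oc4cc(OC)c(OC)c(OC)c4)c(OCC)c3 | intermediate
34 | 5-(benzyloxy)-1,2,3-trimethoxybenzene | COc1cc(OCc2ccccc2)cc(OC)c1OC | intermediate
35 | N-{[2-(benzyloxy)-4,5,6-trimethoxyphenyl]methylidene}-N-methylmethanaminium chloride | C[N+](C)=Cc1c(OCc2ccccc2)cc(OC)c(OC)c1OC.[Cl-] | intermediate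
36 | 2-(benzyloxy)-4,5,6-trimethoxybenzaldehyde | O=Cc1c(OCc2ccccc2)cc(OC)c(OC)c1OC | intermediate
37 | 2-(benzyloxy)-4,5,6-trimethoxyphenyl formate | O=COc1c(OCc2ccccc2)cc(OC)c(OC)c1OC | intermediate
38 | 2-(benzyloxy)-4,5,6-trimethoxyphenol | Oc1c(OCc2ccccc2)cc(OC)c(OC)c1OC | intermediate
39 | pentamer C–D–E–F–G benzyl ether (OBn on C C1) | COc1cc(Oc5c(OCc6ccccc6)cc(OC)c(OC)c5OC)cc(OC)c1Oc2cc(OC)cc(OC)c2Oc3cc(OC)c(Oc4cc(OC)c(OC)c(OC)c4)c(OCC)c3 | intermediate
40 | pentamer phenol (OH on C C1) | COc1cc(Oc5c(O)cc(OC)c(OC)c5OC)cc(OC)c1Oc2cc(OC)cc(OC)c2Oc3cc(OC)c(Oc4cc(OC)c(OC)c(OC)c4)c(OCC)c3 | intermediate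
41 | hexamer B–C–D–E–F–G aldehyde (Br on B C1, OMe on B C3, CHO on B C5) | O=Cc7cc(Br)cc(OC)c7Oc5cc(OC)c(OC)c(OC)c5Oc1cc(OC)c(Oc2cc(OC)cc(OC)c2Oc3cc(OC)c(Oc4cc(OC)c(OC)c(OC)c4)c(OCC)c3)c(OC)c1 | intermediate
42 | hexamer formate (OCHO on B C5) | O=COc7cc(Br)cc(OC)c7Oc5cc(OC)c(OC)c(OC)c5Oc1cc(OC)c(Oc2cc(OC)cc(OC)c2Oc3cc(OC)c(Oc4cc(OC)c(OC)c(OC)c4)c(OCC)c3)c(OC)c1 | intermediate
43 | hexamer phenol (OH on B C5) | Oc7cc(Br)cc(OC)c7Oc5cc(OC)c(OC)c(OC)c5Oc1cc(OC)c(Oc2cc(OC)cc(OC)c2Oc3cc(OC)c(Oc4cc(OC)c(OC)c(OC)c4)c(OCC)c3)c(OC)c1 | intermediate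
44 | hexamer bromide (OMe on B C3 and B C5, Br on B C1) | COc7cc(Br)cc(OC)c7Oc5cc(OC)c(OC)c(OC)c5Oc1cc(OC)c(Oc2cc(OC)cc(OC)c2Oc3cc(OC)c(Oc4cc(OC)c(OC)c(OC)c4)c(OCC)c3)c(OC)c1 | intermediate
45 | 2,4,6-trimethoxyphenol | COc1cc(OC)c(O)c(OC)c1 | starting material
46 | protected heptamer A–G (sixteen OMe, OEt on F C5) | COc7cc(Oc8c(OC)cc(OC)cc8OC)cc(OC)c7Oc5cc(OC)c(OC)c(OC)c5Oc1cc(OC)c(Oc2cc(OC)cc(OC)c2Oc3cc(OC)c(Oc4cc(OC)c(OC)c(OC)c4)c(OCC)c3)c(OC)c1 | intermediate
47 | CNP0351377.0 | Oc1cc(O)c(Oc2cc(O)c(Oc3cc(O)c(O)c(O)c3Oc3cc(O)c(Oc4cc(O)cc(O)c4Oc4cc(O)c(Oc5cc(O)c(O)c(O)c5)c(O)c4)c(O)c3)c(O)c2)c(O)c1 | target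

Total step count: 25.
Longest linear sequence: 17 steps (steps 1–4, 9–11, 13–15, 19–25). The branch through steps 5–8 is equally long.

Steps most likely to fail

1. Step 9.
- What may go wrong: the terminal aryl ethynyl ether may oligomerise on heating before it meets the vinylketene. Because it is less nucleophilic than an alkyl or silyl ynol ether, the vinylketene may instead reclose or dimerise. The product phenol may also be acylated by the vinylketene (a basic methanolysis at work-up reverses this) or add to unreacted alkyne.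
- Fallback: it sets out from 11, 29 and 4 and comes back at 24, bringing in ring F in the way rings D and B are brought in. SNAr of 11 on 29 (K2CO3, DMF, 90 °C) should give 5-bromo-3-methoxy-2-(3,4,5-trimethoxyphenoxy)benzaldehyde F1. Baeyer–Villiger oxidation with mCPBA gives 5-bromo-3-methoxy-2-(3,4,5-trimethoxyphenoxy)phenyl formate F2, and methanolysis gives 5-bromo-3-methoxy-2-(3,4,5-trimethoxyphenoxy)phenol F3. Ethylation with EtI and K2CO3 gives 5-bromo-1-ethoxy-3-methoxy-2-(3,4,5-trimethoxyphenoxy)benzene F4. Ullmann coupling of F4 with phenol 4 (CuI, picolinic acid, K3PO4, DMSO, 100 °C) gives 24.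

2. Step 19.
- What may go wrong: coupling of the crowded, very electron-rich phenoxide of 38 may be slow. That would leave time for protodebromination of the valuable bromide 33 and for oxidation of 38.
- Fallback: it sets out from 29, 38 and 25 and comes back at 39. It moves the copper step to the monomer stage, where the bromide is cheaper and less electron-rich, and joins the oligomer by SNAr.
  - Acetalisation of 29 (ethylene glycol, TsOH, PhMe, Dean–Stark trap) switches off the C–F bond and gives 2-(5-bromo-2-fluoro-3-methoxyphenyl)-1,3-dioxolane F5.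
  - Ullmann coupling with 38 gives 2-{5-[2-(benzyloxy)-4,5,6-trimethoxyphenoxy]-2-fluoro-3-methoxyphenyl}-1,3-dioxolane F6.
  - Aqueous HCl in THF gives 5-[2-(benzyloxy)-4,5,6-trimethoxyphenoxy]-2-fluoro-3-methoxybenzaldehyde F7.
  - SNAr with 25 (Cs2CO3, DMSO, 120 °C) gives the pentamer aldehyde F8.
  - mCPBA gives the pentamer formate F9, methanolysis gives the pentamer phenol F10, and MeI with K2CO3 gives 39.

3. Step 25.
- What may go wrong: boron aryloxides may precipitate before all seventeen ethers are cleaved, and the free polyphenol may oxidise in air during isolation.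
- Fallback: it sets out from 46 and comes back at 47, and the crude polyphenol is not purified as such. After the BBr3 treatment, MeOH quench and evaporation, the residue is acetylated (Ac2O, pyridine, rt) to the heptadecaacetate F11. This derivative is stable, can be chromatographed on silica, and can be separated from under-dealkylated material. Acid methanolysis (HCl in MeOH made from AcCl, 0 °C to rt, Ar) and evaporation then give 47.

Further compounds
F1 | step 9 | 5-bromo-3-methoxy-2-(3,4,5-trimethoxyphenoxy)benzaldehyde | O=Cc1cc(Br)cc(OC)c1Oc2cc(OC)c(OC)c(OC)c2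
F2 | step 9 | 5-bromo-3-methoxy-2-(3,4,5-trimethoxyphenoxy)phenyl formate | O=COc1cc(Br)cc(OC)c1Oc2cc(OC)c(OC)c(OC)c2
F3 | step 9 | 5-bromo-3-methoxy-2-(3,4,5-trimethoxyphenoxy)phenol | Oc1cc(Br)cc(OC)c1Oc2cc(OC)c(OC)c(OC)c2
F4 | step 9 | 5-bromo-1-ethoxy-3-methoxy-2-(3,4,5-trimethoxyphenoxy)benzene | CCOc1cc(Br)cc(OC)c1Oc2cc(OC)c(OC)c(OC)c2
F5 | step 19 | 2-(5-bromo-2-fluoro-3-methoxyphenyl)-1,3-dioxolane | COc1cc(Br)cc(C2OCCO2)c1F
F6 | step 19 | 2-{5-[2-(benzyloxy)-4,5,6-trimethoxyphenoxy]-2-fluoro-3-methoxyphenyl}-1,3-dioxolane | COc1cc(Oc2c(OCc3ccccc3)cc(OC)c(OC)c2OC)cc(C2OCCO2)c1F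
F7 | step 19 | 5-[2-(benzyloxy)-4,5,6-trimethoxyphenoxy]-2-fluoro-3-methoxybenzaldehyde | COc1cc(Oc2c(OCc3ccccc3)cc(OC)c(OC)c2OC)cc(C=O)c1F
F8 | step 19 | pentamer aldehyde (39 with CHO in place of OMe on D C5) | O=Cc1cc(Oc5c(OCc6ccccc6)cc(OC)c(OC)c5OC)cc(OC)c1Oc2cc(OC)cc(OC)c2Oc3cc(OC)c(Oc4cc(OC)c(OC)c(OC)c4)c(OCC)c3
F9 | step 19 | pentamer formate (OCHO on D C5) | O=COc1cc(Oc5c(OCc6ccccc6)cc(OC)c(OC)c5OC)cc(OC)c1Oc2cc(OC)cc(OC)c2Oc3cc(OC)c(Oc4cc(OC)c(OC)c(OC)c4)c(OCC)c3
F10 | step 19 | pentamer phenol (OH on D C5, OBn on C C1) | Oc1cc(Oc5c(OCc6ccccc6)cc(OC)c(OC)c5OC)cc(OC)c1Oc2cc(OC)cc(OC)c2Oc3cc(OC)c(Oc4cc(OC)c(OC)c(OC)c4)c(OCC)c3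
F11 | step 25 | heptadecaacetate of 47 | CC(=O)Oc1cc(OC(C)=O)c(Oc2cc(OC(C)=O)c(Oc3cc(OC(C)=O)c(OC(C)=O)c(OC(C)=O)c3Oc3cc(OC(C)=O)c(Oc4cc(OC(C)=O)cc(OC(C)=O)c4Oc4cc(OC(C)=O)c(Oc5cc(OC(C)=O)c(OC(C)=O)c(OC(C)=O)c5)c(OC(C)=O)c4)c(OC(C)=O)c3)c(OC(C)=O)c2)c(OC(C)=O)c1
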